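**Retrosynthetic overview**
1. Target 16 ⇐ O-debenzylation of trans-dihydrobenzofuran 15 ⇐ acid-mediated C2 epimerisation and loss of the spare ether arm from cis-14.
2. Key step: the C2–C3 bond of the dihydrofuran ring by enantioselective rhodium-carbene 1,5 C–H insertion of diaryldiazomethane 13 into one of two equivalent 2,4-bis(benzyloxy)benzyl ether arms. The unused arm serves as the O4 protecting group.
3. Diazo 13 ⇐ hydrazone 12 ⇐ nitrile 8 + aryllithium 10 (C3–ring B bond), then exchange of the ketimine NH for NNH2.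
4. Nitrile 8 ⇐ B-alkyl Suzuki coupling (ring A–CH2CH2–ring D) ⇐ double SNAr of two equivalents of alcohol 2 on 4-bromo-2,6-difluorobenzonitrile 3.
5. Ring order: benzene rings A, B, C and D are all bought; the only ring formed is the dihydrofuran, in step 5.

Assumption: 1, 3, 6 and 9 are catalogue chemicals, and Rh2(PTAD)4 is chosen by analogy with simpler 2-benzyloxybenzophenone-derived carbenes; the catalyst enantiomer that furnishes the 3S product in a pilot run is the one used.

**Step 1**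
Reactants: 1 2,4-bis(benzyloxy)benzaldehyde
Product: 2 [2,4-bis(benzyloxy)phenyl]methanol
Conditions: NaBH4, THF/MeOH (4:1), 0 °C → rt
Reagents that add atoms: none
Why: Chemoselective borohydride reduction of an aryl aldehyde to the benzylic alcohol, with the benzyl ethers inert and no stereocentre formed.

**Step 2**
Reactants: 2 [2,4-bis(benzyloxy)phenyl]methanol (first equivalent); 3 4-bromo-2,6-difluorobenzonitrile
Product: 5 4-bromo-2,6-bis{[2,4-bis(benzyloxy)phenyl]methoxy}benzonitrile, via fluoro monoether 4 (not isolated)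
Conditions: NaH (2.4 equiv), THF/DMF (4:1), 0 → 50 °C (2.2 equiv of 2 in total)
Reagents that add atoms: [2,4-bis(benzyloxy)phenyl]methanol (the second equivalent of 2), OCc1ccc(OCc2ccccc2)cc1OCc1ccccc1
Why: Two-fold nucleophilic aromatic substitution (SNAr) in which one molecule of the sodium alkoxide of 2 displaces each of the two fluorides ortho to the nitrile, fluoride being displaced far faster than the para bromide, which therefore survives for step 3; no stereocentre is formed.

**Step 3**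
Reactants: 5 4-bromo-2,6-bis{[2,4-bis(benzyloxy)phenyl]methoxy}benzonitrile; 6 1-(benzyloxy)-4-ethenylbenzene
Product: 8 2,6-bis{[2,4-bis(benzyloxy)phenyl]methoxy}-4-{2-[4-(benzyloxy)phenyl]ethyl}benzonitrile, via alkylborane 7 (not isolated)
Conditions: 6, 9-BBN, THF, rt; then 5, PdCl2(dppf) (5 mol %), 3 M aq NaOH, THF, 65 °C
Reagents that add atoms: none
Why: Anti-Markovnikov hydroboration of the styrene followed by B-alkyl Suzuki–Miyaura coupling (oxidative addition of zerovalent palladium into the only C–Br bond) installs the saturated two-carbon tether in one pot, the hindered 2,6-dialkoxybenzonitrile being inert to aqueous base; no stereocentre is formed.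

**Step 4**
Reactants: 8 2,6-bis{[2,4-bis(benzyloxy)phenyl]methoxy}-4-{2-[4-(benzyloxy)phenyl]ethyl}benzonitrile; 9 1,3-bis(benzyloxy)-5-bromobenzene
Product: 12 [3,5-bis(benzyloxy)phenyl](2,6-bis{[2,4-bis(benzyloxy)phenyl]methoxy}-4-{2-[4-(benzyloxy)phenyl]ethyl}phenyl)methanone hydrazone, via aryllithium 10 (not isolated), via ketimine 11 (not isolated)
Conditions: 9, n-BuLi, THF, −78 °C; 8, −78 → 0 °C; AcOH; then N2H4·H2O (30 equiv), EtOH, 80 °C
Reagents that add atoms: hydrazine (used as the monohydrate), NN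
Why: Bromine–lithium exchange and 1,2-addition of the aryllithium to the nitrile give a hindered N–H ketimine that resists hydrolysis, and transimination with hydrazine (addition–elimination with loss of NH3) turns it into the free hydrazone without ever having to condense a di-ortho-substituted benzophenone; no stereocentre is formed.

**Step 5**
Reactants: 12 [3,5-bis(benzyloxy)phenyl](2,6-bis{[2,4-bis(benzyloxy)phenyl]methoxy}-4-{2-[4-(benzyloxy)phenyl]ethyl}phenyl)methanone hydrazone
Product: 14 (2R,3S)-2-[2,4-bis(benzyloxy)phenyl]-3-[3,5-bis(benzyloxy)phenyl]-4-{[2,4-bis(benzyloxy)phenyl]methoxy}-6-{2-[4-(benzyloxy)phenyl]ethyl}-2,3-dihydro-1-benzofuran (2,3-cis), via diazo compound 13 (not isolated)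
Conditions: MnO2 (10 equiv), CH2Cl2, rt, dark; filter; filtrate added slowly to Rh2(PTAD)4 (1 mol %, enantiomer giving the 3S configuration), CH2Cl2, 0 °C
Reagents that add atoms: none
Why: Hydrazone oxidation gives the diaryldiazomethane, whose donor/donor rhodium carbene undergoes enantioselective intramolecular 1,5 C–H insertion into the hydridic O–CH2–aryl bond of either of the two symmetry-equivalent ether arms, the chiral carboxylate pocket of the dirhodium tetrakis[(1-adamantyl)(phthalimido)acetate] catalyst fixing C3 as S while the concerted insertion sets C2 as R (2,3-cis).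

**Step 6**
Reactants: 14 (2R,3S)-2-[2,4-bis(benzyloxy)phenyl]-3-[3,5-bis(benzyloxy)phenyl]-4-{[2,4-bis(benzyloxy)phenyl]methoxy}-6-{2-[4-(benzyloxy)phenyl]ethyl}-2,3-dihydro-1-benzofuran
Product: 15 (2S,3S)-2-[2,4-bis(benzyloxy)phenyl]-3-[3,5-bis(benzyloxy)phenyl]-6-{2-[4-(benzyloxy)phenyl]ethyl}-2,3-dihydro-1-benzofuran-4-ol (2,3-trans)
Conditions: TFA (10 equiv), C6HMe5 (5 equiv), CH2Cl2, 0 °C, 1 h; NaHCO3 quench
Reagents that add atoms: none
Why: Brønsted acid ionises both 2,4-dialkoxybenzylic C–O bonds, so the spare arm on O4 leaves as a benzylic cation trapped by pentamethylbenzene (Friedel–Crafts alkylation) while reversible heterolysis of the ring C2–O1 bond and re-closure by either of the two symmetry-equivalent ring A phenols (thermodynamic epimerisation) inverts C2 from R to the more stable trans S configuration, the C3 stereocentre (S) not being involved.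

**Step 7**
Reactants: 15 (2S,3S)-2-[2,4-bis(benzyloxy)phenyl]-3-[3,5-bis(benzyloxy)phenyl]-6-{2-[4-(benzyloxy)phenyl]ethyl}-2,3-dihydro-1-benzofuran-4-ol
Product: 16 (2S,3S)-2-(2,4-dihydroxyphenyl)-3-(3,5-dihydroxyphenyl)-6-[2-(4-hydroxyphenyl)ethyl]-2,3-dihydro-1-benzofuran-4-ol (CNP0329616.1)
Conditions: H2 (1 atm), 10% Pd/C, EtOAc/MeOH (1:1), rt; stopped after uptake of 5 equiv H2
Reagents that add atoms: none
Why: Neutral catalytic hydrogenolysis cleaves the five primary aryl benzyl ethers much faster than the secondary, ring-constrained C2–O1 bond, so both stereocentres and the dihydrofuran ring are retained.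

**Compound list**
1 | 2,4-bis(benzyloxy)benzaldehyde | O=Cc1ccc(OCc2ccccc2)cc1OCc1ccccc1 | starting material
2 | [2,4-bis(benzyloxy)phenyl]methanol | OCc1ccc(OCc2ccccc2)cc1OCc1ccccc1 | intermediate
3 | 4-bromo-2,6-difluorobenzonitrile | N#Cc1c(F)cc(Br)cc1F | starting material
4 | 4-bromo-2-fluoro-6-{[2,4-bis(benzyloxy)phenyl]methoxy}benzonitrile | N#Cc1c(F)cc(Br)cc1OCc1ccc(OCc2ccccc2)cc1OCc1ccccc1 | intermediate
5 | 4-bromo-2,6-bis{[2,4-bis(benzyloxy)phenyl]methoxy}benzonitrile | N#Cc1c(OCc2ccc(OCc3ccccc3)cc2OCc2ccccc2)cc(Br)cc1OCc1ccc(OCc2ccccc2)cc1OCc1ccccc1 | intermediate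
6 | 1-(benzyloxy)-4-ethenylbenzene | C=Cc1ccc(OCc2ccccc2)cc1 | starting material
7 | 9-{2-[4-(benzyloxy)phenyl]ethyl}-9-borabicyclo[3.3.1]nonane | C(Cc1ccc(OCc2ccccc2)cc1)B1C2CCCC1CCC2 | intermediate
8 | 2,6-bis{[2,4-bis(benzyloxy)phenyl]methoxy}-4-{2-[4-(benzyloxy)phenyl]ethyl}benzonitrile | N#Cc1c(OCc2ccc(OCc3ccccc3)cc2OCc2ccccc2)cc(CCc2ccc(OCc3ccccc3)cc2)cc1OCc1ccc(OCc2ccccc2)cc1OCc1ccccc1 | intermediate
9 | 1,3-bis(benzyloxy)-5-bromobenzene | Brc1cc(OCc2ccccc2)cc(OCc2ccccc2)c1 | starting material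
10 | [3,5-bis(benzyloxy)phenyl]lithium | [Li]c1cc(OCc2ccccc2)cc(OCc2ccccc2)c1 | intermediate
11 | 1-[3,5-bis(benzyloxy)phenyl]-1-(2,6-bis{[2,4-bis(benzyloxy)phenyl]methoxy}-4-{2-[4-(benzyloxy)phenyl]ethyl}phenyl)methanimine (N–H ketimine) | N=C(c1cc(OCc2ccccc2)cc(OCc2ccccc2)c1)c1c(OCc2ccc(OCc3ccccc3)cc2OCc2ccccc2)cc(CCc2ccc(OCc3ccccc3)cc2)cc1OCc1ccc(OCc2ccccc2)cc1OCc1ccccc1 | intermediate
12 | [3,5-bis(benzyloxy)phenyl](2,6-bis{[2,4-bis(benzyloxy)phenyl]methoxy}-4-{2-[4-(benzyloxy)phenyl]ethyl}phenyl)methanone hydrazone | NN=C(c1cc(OCc2ccccc2)cc(OCc2ccccc2)c1)c1c(OCc2ccc(OCc3ccccc3)cc2OCc2ccccc2)cc(CCc2ccc(OCc3ccccc3)cc2)cc1OCc1ccc(OCc2ccccc2)cc1OCc1ccccc1 | intermediate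
13 | 2-{[3,5-bis(benzyloxy)phenyl](diazo)methyl}-1,3-bis{[2,4-bis(benzyloxy)phenyl]methoxy}-5-{2-[4-(benzyloxy)phenyl]ethyl}benzene | [N-]=[N+]=C(c1cc(OCc2ccccc2)cc(OCc2ccccc2)c1)c1c(OCc2ccc(OCc3ccccc3)cc2OCc2ccccc2)cc(CCc2ccc(OCc3ccccc3)cc2)cc1OCc1ccc(OCc2ccccc2)cc1OCc1ccccc1 | intermediate
14 | (2R,3S)-2-[2,4-bis(benzyloxy)phenyl]-3-[3,5-bis(benzyloxy)phenyl]-4-{[2,4-bis(benzyloxy)phenyl]methoxy}-6-{2-[4-(benzyloxy)phenyl]ethyl}-2,3-dihydro-1-benzofuran (cis) | c1ccccc1COc1ccc(CCc2cc(OCc4ccc(OCc5ccccc5)cc4OCc4ccccc4)c3c(c2)O[C@@H](c2ccc(OCc4ccccc4)cc2OCc2ccccc2)[C@H]3c2cc(OCc3ccccc3)cc(OCc3ccccc3)c2)cc1 | intermediate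
15 | (2S,3S)-2-[2,4-bis(benzyloxy)phenyl]-3-[3,5-bis(benzyloxy)phenyl]-6-{2-[4-(benzyloxy)phenyl]ethyl}-2,3-dihydro-1-benzofuran-4-ol (trans) | c1ccccc1COc1ccc(CCc2cc(O)c3c(c2)O[C@H](c2ccc(OCc4ccccc4)cc2OCc2ccccc2)[C@H]3c2cc(OCc3ccccc3)cc(OCc3ccccc3)c2)cc1 | intermediate
16 | (2S,3S)-2-(2,4-dihydroxyphenyl)-3-(3,5-dihydroxyphenyl)-6-[2-(4-hydroxyphenyl)ethyl]-2,3-dihydro-1-benzofuran-4-ol | Oc1ccc(CCc2cc(O)c3c(c2)O[C@H](c2ccc(O)cc2O)[C@H]3c2cc(O)cc(O)c2)cc1 | target

**Totals and risks**
Total step count: 7. Longest linear sequence: 7 steps (1 → 2 → 5 → 8 → 12 → 14 → 15 → 16); 3, 6 and 9 enter directly.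

Most likely to fail, first: step 5. The carbene carries two ortho ether groups, a pattern for which yield, cis selectivity and ee of the insertion are untested, and azine formation competes. The fallback replaces the carbene by a sulfur-ylide [4+1] annulation of an ortho-quinone methide; it sets out from 8 and comes back to the route at 15. Nitrile 8 is treated with aryllithium 10 as in step 4. The crude ketimine is then heated with TFA, water and C6HMe5 in CH2Cl2 (40 °C), which hydrolyses the C=N bond and removes both ether arms to give the dihydroxy ketone F1. NaBH4 (THF/MeOH, 0 °C) gives the racemic benzhydrol F2, and 4-methylbenzenesulfinic acid (CH2Cl2, rt) converts it into the racemic sulfone F3. Separately, alcohol 2, trans-2,5-dimethylthiolane (the enantiomer that furnishes 15 as drawn) and HBF4·OEt2 (CH2Cl2, 0 °C) give the benzylic sulfonium tetrafluoroborate F4. F3 and F4 are combined with Cs2CO3 (CH2Cl2, −20 °C → rt). Loss of sulfinate from F3 gives the ortho-quinone methide F5; the two ring A hydroxyls are equivalent, so only one quinone methide can form. The ylide of F4 adds to the exocyclic carbon and the phenoxide displaces the sulfide, which closes the ring with the 2,3-trans relationship and the O4 hydroxyl already free, that is, 15. The C2-symmetric sulfide sets the absolute sense, and chiral chromatography raises the ee if needed.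

Second: step 6. The ring-opened benzylic cation could lose the C3 proton (eroding ee at C3) or be captured by the scavenger. The fallback reverses the order and avoids strong acid; it sets out from 14 and comes back at 16. Hydrogenolysis of 14 (H2, 10% Pd/C, EtOAc/MeOH, rt) removes all seven benzyl ethers and cleaves the benzylic C–O bond of the spare arm to give the cis hexaphenol F6. With the para hydroxyl on ring C free, the C2–O1 bond opens to a quinone methide under very mild conditions (pyridinium p-toluenesulfonate, 0.1 equiv, MeCN, 40 °C), and re-closure gives the trans target 16 directly.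

Third: step 4. Hydrazine may fail to attack the carbon of the doubly ortho-substituted ketimine. The fallback forms the N–N bond at nitrogen instead of exchanging at carbon; it sets out from 8 and comes back at 12. The N-lithiated form of ketimine 11, produced by adding 10 to 8, is not quenched but treated with O-(diphenylphosphinyl)hydroxylamine (1.5 equiv, THF, −78 → 0 °C). Electrophilic amination gives hydrazone 12 directly, retaining the nitrile nitrogen. No new compound is made.

**Further compounds**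
F1 | step 5 | (2,6-dihydroxy-4-{2-[4-(benzyloxy)phenyl]ethyl}phenyl)[3,5-bis(benzyloxy)phenyl]methanone | O=C(c1cc(OCc2ccccc2)cc(OCc2ccccc2)c1)c1c(O)cc(CCc2ccc(OCc3ccccc3)cc2)cc1O
F2 | step 5 | racemic 2-{[3,5-bis(benzyloxy)phenyl](hydroxy)methyl}-5-{2-[4-(benzyloxy)phenyl]ethyl}benzene-1,3-diol | OC(c1cc(OCc2ccccc2)cc(OCc2ccccc2)c1)c1c(O)cc(CCc2ccc(OCc3ccccc3)cc2)cc1O
F3 | step 5 | racemic 2-{[3,5-bis(benzyloxy)phenyl](4-methylbenzenesulfonyl)methyl}-5-{2-[4-(benzyloxy)phenyl]ethyl}benzene-1,3-diol | Cc1ccc(cc1)S(=O)(=O)C(c1cc(OCc2ccccc2)cc(OCc2ccccc2)c1)c1c(O)cc(CCc2ccc(OCc3ccccc3)cc2)cc1O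
F4 | step 5 | 1-{[2,4-bis(benzyloxy)phenyl]methyl}-trans-2,5-dimethylthiolan-1-ium tetrafluoroborate (one enantiomer; thiolane stereocentres left unspecified in the SMILES) | CC1CCC(C)[S+]1Cc1ccc(OCc2ccccc2)cc1OCc1ccccc1.F[B-](F)(F)F
F5 | step 5 | 6-{[3,5-bis(benzyloxy)phenyl]methylidene}-3-{2-[4-(benzyloxy)phenyl]ethyl}-5-hydroxycyclohexa-2,4-dien-1-one | O=C1C=C(CCc2ccc(OCc3ccccc3)cc2)C=C(O)C1=Cc1cc(OCc2ccccc2)cc(OCc2ccccc2)c1
F6 | step 6 | (2R,3S)-2-(2,4-dihydroxyphenyl)-3-(3,5-dihydroxyphenyl)-6-[2-(4-hydroxyphenyl)ethyl]-2,3-dihydro-1-benzofuran-4-ol (cis) | Oc1ccc(CCc2cc(O)c3c(c2)O[C@@H](c2ccc(O)cc2O)[C@H]3c2cc(O)cc(O)c2)cc1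
F0 | step 4 | none | none
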